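The cyclohexane of amaurone B (C1 bears the side chain, C2 CHMe, C3 CMeOH, C4 CHOAc, C5 CMeOH, C6 CHOAc) has its C6 oxygen β to, and trans to, the exocyclic carbon on C1, and C5 is quaternary. The ring is therefore disconnected at C1–C6 to a heptanedial whose C6 aldehyde cannot enolise. One amine-catalysed 6-enolexo aldolisation closes the carbocycle, forms C1–C6 and sets both C1 and C6. Its precursor is the C4-acetylated dialdehyde with the C3 and C5 oxygens tied by a diisopropylsilylene bridge; the new formyl group is then extended to the triene and joined to the pyranone.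

Key step: step 9

Remark: locants C1–C6 are the cyclohexane locants defined above and are also used for the acyclic intermediates; the silicon bridge is chosen as diisopropylsilylene because it must span two tertiary alcohols and, in the bicyclic aldol product, one silicon substituent faces the axial hydrogen on C1.

Step 1
Reactants: 1 tiglaldehyde; 2 isopropenylmagnesium bromide
Product: 3 rac-(E)-2,4-dimethylhexa-1,4-dien-3-ol
Conditions: THF, −78 → 0 °C; aq. NH4Cl
Reagents that add atoms: isopropenylmagnesium bromide (2), C=C(C)[Mg]Br
Why: Grignard 1,2-addition to the enal should give the racemic bis-allylic carbinol (future C4) flanked by the C2=C3 and C5=C6 alkenes, the racemate being accepted because the next step resolves it.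

Step 2
Reactants: 3
Product: 4 (S)-1-[(2S,3S)-2,3-dimethyloxiran-2-yl]-2-methylprop-2-en-1-ol
Conditions: Ti(OiPr)4 (0.2 equiv), L-(+)-diisopropyl tartrate (0.25 equiv), t-BuOOH (0.5 equiv), 4 Å MS, CH2Cl2, −20 °C
Reagents that add atoms: tert-butyl hydroperoxide, CC(C)(C)OO
Why: Sharpless asymmetric epoxidation run as a kinetic resolution, in which the L-(+)-tartrate catalyst should epoxidise the trisubstituted alkene of the (S)-carbinol fast and anti (erythro) to the hydroxyl, fixing C2, C3 and C4, while the (R)-carbinol stays behind or is diverted to its isopropenyl epoxide, a separable constitutional isomer.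

Step 3
Reactants: 4
Product: 5 (S)-[(2S,3S)-2,3-dimethyloxiran-2-yl][(S)-2-methyloxiran-2-yl]methanol
Conditions: VO(acac)2 (5 mol%), t-BuOOH (1.5 equiv), CH2Cl2, 0 °C → rt
Reagents that add atoms: tert-butyl hydroperoxide, CC(C)(C)OO
Why: Hydroxyl-directed vanadium-catalysed epoxidation of a 2-substituted secondary allylic alcohol should deliver oxygen anti (erythro) to the C4 hydroxyl, because the vanadate ester transition state avoids A(1,2) strain with the alkene methyl, and this sets C5.

Step 4
Reactants: 5
Product: 6 (1S,2S)-1-[(2S,3S)-2,3-dimethyloxiran-2-yl]-2-methylbut-3-ene-1,2-diol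
Conditions: Me3S+ I− (4 equiv), n-BuLi (3.9 equiv), THF, −10 °C → rt
Reagents that add atoms: trimethylsulfonium iodide, C[S+](C)C.[I-]
Why: One-carbon homologation of a terminal epoxide to an allylic alcohol by dimethylsulfonium methylide (Corey–Chaykovsky-type opening at the CH2 carbon, then ylide-induced elimination of dimethyl sulfide) should turn C6 into a vinyl CH without touching the C5–O bond, so C5 keeps its configuration, and the hindered trisubstituted oxirane should be left alone.

Step 5
Reactants: 6; 7 allylmagnesium chloride
Product: 8 (3S,4S,5R,6S)-3,5,6-trimethylnona-1,8-diene-3,4,5-triol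
Conditions: 7 (6 equiv), CuI (0.3 equiv), THF, −30 → 0 °C; aq. NH4Cl
Reagents that add atoms: allylmagnesium chloride (7), C=CC[Mg]Cl
Why: Copper-catalysed SN2 opening of the 2,3-epoxy alcohol by the allyl nucleophile should occur at the secondary oxirane carbon C2 (the fully substituted C3 is inaccessible) with inversion, which sets C2 and frees the C3 tertiary alcohol with retention.

Step 6
Reactants: 8
Product: 9 (3S,4S,5R,6S)-3,5-dihydroxy-3,5,6-trimethylnona-1,8-dien-4-yl acetate
Conditions: Ac2O (1.5 equiv), DMAP (0.1 equiv), pyridine, CH2Cl2, 0 °C → rt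
Reagents that add atoms: acetic anhydride, CC(=O)OC(C)=O
Why: DMAP-catalysed acylation should select the only secondary hydroxyl (C4) over the two tertiary ones, installing the C4 acetate of the target and leaving a 1,3-diol of two tertiary alcohols.

Step 7
Reactants: 9
Product: 10 C3,C5-O-diisopropylsilylene acetal of 9 (2,2-diisopropyl-1,3-dioxa-2-silacyclohexane; one ring carbon bears methyl and vinyl, the other methyl and the (S)-pent-4-en-2-yl group, the carbon between them the acetoxy group; configurations as in 9)
Conditions: iPr2Si(OTf)2 (1.3 equiv), 2,6-lutidine (3 equiv), CH2Cl2, 0 °C → reflux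
Reagents that add atoms: diisopropylsilyl bis(trifluoromethanesulfonate), CC(C)[Si](OS(=O)(=O)C(F)(F)F)(OS(=O)(=O)C(F)(F)F)C(C)C
Why: Cyclic silylene acetal formation, in which the bis-electrophilic silyl ditriflate should silylate one tertiary alcohol and close onto the syn-1,3-related second one to a six-membered ring, masks both tertiary hydroxyls (no lactols with the later aldehydes) and ties C3 to C5.

Step 8
Reactants: 10
Product: 12 silylene-bridged C4-acetoxy heptanedial (OHC–C1H2–C2HMe–C3Me(O)–C4H(OAc)–C5Me(O)–C6HO with the C3 and C5 oxygens joined by Si(iPr)2), via bis-ozonide 11 (not isolated)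
Conditions: O3, CH2Cl2, −78 °C; then PPh3, −78 °C → rt
Reagents that add atoms: ozone, [O-][O+]=O
Why: Ozonolysis with reductive work-up should cleave both terminal alkenes at once, the allyl group to the enolisable C1 acetaldehyde arm and the vinyl group to the non-enolisable C6 aldehyde, while the acetate and the silylene acetal are inert to ozone.

Step 9
Reactants: 12
Product: 13 cyclohexane β-hydroxy aldehyde (C1 CHO, C2 Me, C3 Me/O–Si, C4 OAc, C5 Me/O–Si, C6 OH; the four ring oxygens on one face, the formyl group and the C2, C3 and C5 methyls on the other)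
Conditions: D-proline (30 mol%), DMSO, rt, 0.05 M
Reagents that add atoms: none
Why: D-proline condenses with the C1 formylmethyl arm, the only enolisable carbonyl, and the enamine carbon C1 adds to the C6 aldehyde, which the carboxylic acid of the catalyst activates by hydrogen bonding, before hydrolysis of the iminium ion releases the β-hydroxy aldehyde. The closest known reaction type is the proline-catalysed enolexo aldolisation of heptanedials to trans-2-hydroxycyclohexanecarbaldehydes. The cyclohexane closes in the 6-enolexo-exo-trig mode. C1 is controlled by the silylene bridge, which holds C3–O and C5–O diaxial in the forming chair and so closes the axial site on C1 to the enamine carbon, forcing it equatorial and cis to the C2 methyl; C6 is controlled by the axial C2 methyl, which the carbonyl oxygen avoids by staying equatorial, gauche to the enamine as the hydrogen bond requires, so that the C6 hydroxyl should end up trans to the C1 formyl group. The step needs donor/acceptor chemoselectivity, secured by the quaternary oxygenated C5 that leaves the C6 aldehyde unable to enolise, and facial selectivity, secured by the bridged chair and reinforced by D-proline, whose sense of anti-aldolisation coincides with it. Loss of water from the product is the main side reaction and should be limited by the mild, weakly acidic conditions.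

Step 10
Reactants: 13; 14 2-(triphenylphosphoranylidene)propanal
Product: 15 (E)-2-methyl-3-(cyclohexyl)propenal (13 with CHO replaced by CH=C(Me)CHO; C6 hydroxyl free)
Conditions: crude 13, 14 (2 equiv), toluene, 80 °C
Reagents that add atoms: 2-(triphenylphosphoranylidene)propanal (14), CC(C=O)=P(c1ccccc1)(c1ccccc1)c1ccccc1
Why: Wittig olefination with a stabilised α-methyl ylide should give the (E)-trisubstituted enal (ring trans to CHO by thermodynamic control), the neutral, weakly basic ylide sparing the free C6 hydroxyl, the acetate and the C1 stereocentre, which is no longer α to a carbonyl once the alkene is formed.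

Step 11
Reactants: 15
Product: 16 C6 acetate of 15 (C4,C6-diacetate)
Conditions: Ac2O (2 equiv), DMAP (0.2 equiv), pyridine, CH2Cl2, rt
Reagents that add atoms: acetic anhydride, CC(=O)OC(C)=O
Why: DMAP-catalysed acetylation should esterify the only free hydroxyl (C6, secondary), the tertiary oxygens being held in the silylene acetal.

Step 12
Reactants: 16; 17 (triphenylphosphoranylidene)acetaldehyde
Product: 18 (2E,4E)-4-methyl-5-(cyclohexyl)penta-2,4-dienal (16 extended by CH=CH)
Conditions: 17 (1.2 equiv), toluene, 70 °C
Reagents that add atoms: (triphenylphosphoranylidene)acetaldehyde (17), O=CC=P(c1ccccc1)(c1ccccc1)c1ccccc1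
Why: Wittig two-carbon homologation with the stabilised formylmethylene ylide should give the (E)-disubstituted alkene, and the near-stoichiometric amount of ylide limits a second homologation of the product.

Step 13
Reactants: 19 methyl 2-methyl-3-oxopentanoate; 20 N-methoxy-N-methylpropanamide
Product: 21 methyl 2,4-dimethyl-3,5-dioxoheptanoate (mixture of stereoisomers and enol forms)
Conditions: NaH (1.1 equiv), THF, 0 °C; n-BuLi (1.1 equiv), 0 °C; then 20, −78 °C → rt; aq. HCl
Reagents that add atoms: N-methoxy-N-methylpropanamide (20), CCC(=O)N(C)OC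
Why: Claisen-type C-acylation of the β-keto ester 1,3-dianion at its γ-carbon by the N-methoxy-N-methylamide should give the triketide chain, the chelated tetrahedral intermediate preventing over-addition.

Step 14
Reactants: 21
Product: 22 6-ethyl-4-hydroxy-3,5-dimethyl-2H-pyran-2-one
Conditions: DBU (1.5 equiv), toluene, reflux
Reagents that add atoms: none
Why: Base-mediated enol lactonisation (acyl substitution of the methyl ester by the C5 enolate oxygen) should close the 2-pyranone ring with loss of methanol.

Step 15
Reactants: 22
Product: 23 6-ethyl-2-methoxy-3,5-dimethyl-4H-pyran-4-one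
Conditions: MeOTf (1.2 equiv), CH2Cl2, rt; aq. NaHCO3
Reagents that add atoms: methyl trifluoromethanesulfonate, COS(=O)(=O)C(F)(F)F
Why: O-alkylation of the neutral hydroxypyranone by a hard methylating agent should take place at the lactone carbonyl oxygen, and proton loss from the hydroxypyrylium ion then gives the 2-methoxy-4-pyranone rather than the 4-methoxy-2-pyranone.

Step 16
Reactants: 23; 18
Product: 25 aldol adduct pyranone–CH(Me)–CH(OH)–CH=CH–C(Me)=CH–cyclohexane (mixture of diastereomers at the two new centres), via lithiated pyranone 24 (not isolated)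
Conditions: 23 (2.5 equiv), LiN(SiMe3)2 (2.4 equiv), THF, −78 °C; then 18, −78 °C; aq. NH4Cl at −78 °C
Reagents that add atoms: none
Why: Aldol addition of the pyranone-stabilised (vinylogous enolate) carbanion of the 6-ethyl group should occur 1,2 at the dienal, faster at −78 °C than any attack on the hindered acetates, and both new stereocentres disappear in the next step.

Step 17
Reactants: 25
Product: 27 C3,C5-O-diisopropylsilylene amaurone B, via dienylic mesylate 26 (not isolated)
Conditions: MsCl (1.5 equiv), Et3N (3 equiv), CH2Cl2, 0 °C; then DBU (3 equiv), 0 °C → rt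
Reagents that add atoms: none
Why: Mesylation followed by E1cB elimination through the pyranone-stabilised carbanion should give the conjugated triene, the new trisubstituted alkene forming as the thermodynamically preferred E isomer in which the chain avoids the pyranone C5 methyl.

Step 18
Reactants: 27
Product: 28 amaurone B
Conditions: HF·pyridine, pyridine, THF, 0 °C → rt
Reagents that add atoms: none
Why: Fluoride-mediated cleavage of the silylene acetal (driven by Si–F bond formation) should free the two tertiary alcohols under buffered conditions that leave both acetates, the triene and the pyranone intact, acetyl migration to a tertiary hydroxyl being unfavourable.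

Compound list
1 | tiglaldehyde, (E)-2-methylbut-2-enal | C/C=C(C)/C=O | starting material
2 | isopropenylmagnesium bromide | C=C(C)[Mg]Br | starting material
3 | rac-(E)-2,4-dimethylhexa-1,4-dien-3-ol | C/C=C(C)/C(O)C(C)=C | intermediate
4 | (S)-1-[(2S,3S)-2,3-dimethyloxiran-2-yl]-2-methylprop-2-en-1-ol | C[C@@H]1O[C@@]1(C)[C@@H](O)C(C)=C | intermediate
5 | (S)-[(2S,3S)-2,3-dimethyloxiran-2-yl][(S)-2-methyloxiran-2-yl]methanol | C[C@@H]1O[C@@]1(C)[C@@H](O)[C@]1(C)CO1 | intermediate
6 | (1S,2S)-1-[(2S,3S)-2,3-dimethyloxiran-2-yl]-2-methylbut-3-ene-1,2-diol | C[C@@H]1O[C@@]1(C)[C@@H](O)[C@@](C)(O)C=C | intermediate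
7 | allylmagnesium chloride | C=CC[Mg]Cl | starting material
8 | (3S,4S,5R,6S)-3,5,6-trimethylnona-1,8-diene-3,4,5-triol | C=CC[C@H](C)[C@@](C)(O)[C@@H](O)[C@@](C)(O)C=C | intermediate
9 | (3S,4S,5R,6S)-3,5-dihydroxy-3,5,6-trimethylnona-1,8-dien-4-yl acetate | C=CC[C@H](C)[C@@](C)(O)[C@@H](OC(C)=O)[C@@](C)(O)C=C | intermediate
10 | C3,C5-O-diisopropylsilylene acetal of 9 | C=CC[C@H](C)[C@@](C)(O[Si]1(C(C)C)C(C)C)[C@@H](OC(C)=O)[C@@](C)(O1)C=C | intermediate
11 | bis-ozonide of 10 (both terminal alkenes as 1,2,4-trioxolanes, mixture at the ozonide carbons) | C1(OCOO1)C[C@H](C)[C@@](C)(O[Si]2(C(C)C)C(C)C)[C@@H](OC(C)=O)[C@@](C)(O2)C1OCOO1 | intermediate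
12 | silylene-bridged C4-acetoxy heptanedial (key-step precursor) | O=CC[C@H](C)[C@@](C)(O[Si]1(C(C)C)C(C)C)[C@@H](OC(C)=O)[C@@](C)(O1)C=O | intermediate
13 | silylene-bridged cyclohexane β-hydroxy aldehyde (key-step product) | O=C[C@@H]2[C@H](C)[C@@](C)(O[Si]1(C(C)C)C(C)C)[C@@H](OC(C)=O)[C@@](C)(O1)[C@H]2O | intermediate
14 | 2-(triphenylphosphoranylidene)propanal | CC(C=O)=P(c1ccccc1)(c1ccccc1)c1ccccc1 | starting material
15 | (E)-enal, C6 hydroxyl free | O=C/C(C)=C/[C@@H]2[C@H](C)[C@@](C)(O[Si]1(C(C)C)C(C)C)[C@@H](OC(C)=O)[C@@](C)(O1)[C@H]2O | intermediate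
16 | (E)-enal, C4,C6-diacetate | O=C/C(C)=C/[C@@H]2[C@H](C)[C@@](C)(O[Si]1(C(C)C)C(C)C)[C@@H](OC(C)=O)[C@@](C)(O1)[C@H]2OC(C)=O | intermediate
17 | (triphenylphosphoranylidene)acetaldehyde | O=CC=P(c1ccccc1)(c1ccccc1)c1ccccc1 | starting material
18 | (2E,4E)-dienal | O=C/C=C/C(C)=C/[C@@H]2[C@H](C)[C@@](C)(O[Si]1(C(C)C)C(C)C)[C@@H](OC(C)=O)[C@@](C)(O1)[C@H]2OC(C)=O | intermediate
19 | methyl 2-methyl-3-oxopentanoate | CCC(=O)C(C)C(=O)OC | starting material
20 | N-methoxy-N-methylpropanamide | CCC(=O)N(C)OC | starting material
21 | methyl 2,4-dimethyl-3,5-dioxoheptanoate | CCC(=O)C(C)C(=O)C(C)C(=O)OC | intermediate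
22 | 6-ethyl-4-hydroxy-3,5-dimethyl-2H-pyran-2-one | CCc1oc(=O)c(C)c(O)c1C | intermediate
23 | 6-ethyl-2-methoxy-3,5-dimethyl-4H-pyran-4-one | CCc1oc(OC)c(C)c(=O)c1C | intermediate
24 | lithium salt of 23 deprotonated at the ethyl CH2 | [Li+].C[CH-]c1oc(OC)c(C)c(=O)c1C | intermediate
25 | aldol adduct of 24 and 18 (secondary dienylic alcohol, diastereomer mixture) | COc1oc(C(C)C(O)/C=C/C(C)=C/[C@@H]2[C@H](C)[C@@](C)(O[Si]3(C(C)C)C(C)C)[C@@H](OC(C)=O)[C@@](C)(O3)[C@H]2OC(C)=O)c(C)c(=O)c1C | intermediate
26 | methanesulfonate of 25 | COc1oc(C(C)C(OS(C)(=O)=O)/C=C/C(C)=C/[C@@H]2[C@H](C)[C@@](C)(O[Si]3(C(C)C)C(C)C)[C@@H](OC(C)=O)[C@@](C)(O3)[C@H]2OC(C)=O)c(C)c(=O)c1C | intermediate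
27 | C3,C5-O-diisopropylsilylene amaurone B | COc1oc(/C(C)=C/C=C/C(C)=C/[C@@H]2[C@H](C)[C@@](C)(O[Si]3(C(C)C)C(C)C)[C@@H](OC(C)=O)[C@@](C)(O3)[C@H]2OC(C)=O)c(C)c(=O)c1C | intermediate
28 | amaurone B | COc1oc(/C(C)=C/C=C/C(C)=C/[C@@H]2[C@H](C)[C@@](C)(O)[C@@H](OC(C)=O)[C@@](C)(O)[C@H]2OC(C)=O)c(C)c(=O)c1C | target

Total step count: 18 (steps 1–12 and 16–18 on the main line, steps 13–15 for the pyranone).
Longest linear sequence: 15 steps (1–12, then 16–18).

Steps most likely to fail

Step 9 (key aldolisation). The enamine may add too slowly to the neopentyl-type C6 aldehyde, so that intermolecular aldol oligomerisation takes over. The β-hydroxy aldehyde may also lose water by amine-catalysed elimination, or facial control may erode if the silylene ring leaves the reactive chair. The fallback replaces enamine activation by a Mukaiyama aldol. Setting out from 12, the only enolisable aldehyde would be converted with Et3SiOTf and Et3N (CH2Cl2, −78 → 0 °C) into the triethylsilyl enol ether F1. BF3·OEt2 in CH2Cl2 at −78 °C would then activate the C6 aldehyde, and the enol silane should close the same C1–C6 bond through an open transition state in the same bridged chair. Aqueous work-up returns the β-hydroxy aldehyde 13.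

Step 7 (silylene bridge). The second Si–O bond to a tertiary, fully flanked oxygen may fail to close, leaving an open silyl triflate or silanol, and the Lewis-acidic triflate may ionise the tertiary allylic C5–O bond. The fallback builds the tether stepwise by hydrosilane dehydrocoupling. Setting out from 9, the less hindered tertiary hydroxyl at C5 would be silylated with chlorodiisopropylsilane, imidazole and DMAP in DMF to give the hydrosilyl ether F2. Catalytic B(C6F5)3 (2 mol%, toluene, rt) should then couple the Si–H bond with the C3 hydroxyl under loss of dihydrogen, closing the same ring and rejoining the route at 10.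

Step 5 (allyl opening). Substitution at the secondary oxirane carbon next to a fully substituted centre may be slow in the bis-alkoxide aggregate, so that halide opening by the magnesium salt or base-induced isomerisation of the oxirane competes. The fallback forms the C2–allyl bond before the second oxirane exists. Setting out from 4, the same copper-catalysed allyl opening would be run on the mono-alkoxide, whose C5 is still sp2, to give the diol F3. VO(acac)2 and t-BuOOH should then epoxidise the isopropenyl group anti to the C4 hydroxyl to give the epoxy diol F4. Sulfonium ylide homologation of this terminal oxirane gives triol 8, where the route is rejoined.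

Further compounds
F1 | step 9 | triethylsilyl enol ether of the C1 aldehyde arm of 12 (E/Z mixture) | CC[Si](CC)(CC)OC=C[C@H](C)[C@@](C)(O[Si]1(C(C)C)C(C)C)[C@@H](OC(C)=O)[C@@](C)(O1)C=O
F2 | step 7 | C5-O-diisopropylsilyl (Si–H) ether of 9 | C=CC[C@H](C)[C@@](C)(O)[C@@H](OC(C)=O)[C@@](C)(O[SiH](C(C)C)C(C)C)C=C
F3 | step 5 | (3S,4R,5S)-2,4,5-trimethylocta-1,7-diene-3,4-diol | C=CC[C@H](C)[C@@](C)(O)[C@@H](O)C(C)=C
F4 | step 5 | F3 with the isopropenyl group converted into the (S)-2-methyloxiran-2-yl group | C=CC[C@H](C)[C@@](C)(O)[C@@H](O)[C@]1(C)CO1
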